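## The problem

CNP0148909.1 (39) is a trans-fused decalin with two exocyclic methylene groups, an α-ketol, two methyl-bearing quaternary carbons and a two-carbon bridge to a β-substituted γ-butyrolactone. In this proposal the skeleton is numbered C1 (ring carbon of the isolated methylene), C2, C3, C4 (isobutyrate), C5 (ring-fusion CH), C6 (ring-fusion C–CH3), C7 (CHOH), C8 (C=O), C9 (C=CH2), C10 (C–CH3 and side chain), C11 (CH2), C12 (CH–O-tigloyl), C13 (lactone CH), C14 (OCH2), C15 (CH2) and C16 (lactone C=O); ring A is C1–C6, ring B is C5–C10, and β is the face of the C6 methyl group. Seven stereocentres have to be set (4R,5R,6R,7R,10R,12R,13R in this numbering). C5, C6 and C10 are contiguous and the C6 and C10 methyl groups are syn-diaxial, so reagents reach C4, C7 and C8 from the α face only: the equatorial 7β-hydroxyl is therefore easy and the equatorial 4α-ester, whose hydrogen lies on the blocked β face, is hard, while C12 and C13 are too far from the rings to be controlled by them. The groups that limit the choice of reagents are the 9-methylene-8-ketone with its C7 hydroxyl (Michael acceptor, ketol shift), the C1 methylene (no ozone, peracid or unselective borane once it exists), the C5 hydrogen for as long as C4 is a ketone, and the oxygens O12 and O14, which are both γ to C16 and can each close a lactone. The opening the structure offers is the C1 methylene beside the quaternary C6, with oxygen on C4 and C7: C2–C5 can be read as a 2-silyloxydiene and C7–C6–C1(=CH2) as an α-methyl allenyl ketone, so that one cycloaddition forms C5–C6 and C1–C2, both rings and the C1 methylene.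

## Retrosynthesis

**C9 methylene (39 ⇒ 37).** The C9=CH2 bond is cut first, back to ketone 37. This keeps the methylene ketone out of every earlier step, where fluoride, boranes and amines would add to it. The forward reaction is a Mannich condensation with formaldehyde and loss of the amine. It can only end at C9, because C7 has a single hydrogen and a Mannich adduct there cannot eliminate.

**Lactone (37 ⇒ 34 ⇒ 33 ⇒ 31).** The lactone is opened at O14–C16 to acid 34, whose carboxyl comes from the terminal vinyl group of 31 through alcohol 33. A cut at C14–O with C16 preformed would need an oxidative alkene cleavage, which the C1 methylene forbids. A monosubstituted vinyl group can instead be hydroborated by a rhodium catalyst that ignores 1,1-disubstituted alkenes. Because O12 and O14 are both γ to C16, the tiglate is placed on O12 before C16 is oxidised, and O14 stays silylated until the acid exists. The acid step that closes the lactone also releases the C8 ketone and the C7 hydroxyl.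

**C12–C13 bond (31 ⇒ 30 ⇒ 29 ⇒ 27 + 28).** Diol 29 is the anti adduct of primary alcohol 27 and vinyl ethylene carbonate 28. An aldol cut would bring C14 in at the acid level and need a hydride later; the allylation sets C12 and C13 in one catalyst-controlled event and delivers C14 as CH2OH and C15–C16 as vinyl. 27 has no side-chain stereocentre. The forward step must be anti-selective and must override the remote C10 centre.

**Ring A oxygen (27 ⇒ 26 ⇒ 25 ⇒ 24 ⇒ 23).** No skeletal bond is cut; the order is what matters. Hydride would attack the C4 ketone 24 from the open α face and give the axial alcohol, so a thermodynamically controlled electron-transfer reduction is used to give 25. That reduction tolerates no second ketone and no α-oxygenated ketone, so ring B must be in a non-carbonyl form when 24 is released from enol ether 23. Acylation (26) and removal of the primary silyl group (27) follow.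

**Ring B oxidation pattern (23 ⇒ 22 ⇒ 21 ⇒ 20 ⇒ 19 ⇒ 18).** The cycloadduct 18 has C7=O and C8H2; the target has C7–OH and C8=O. Hydroxylation at C8 (19) and oxidation give the diosphenol 20, whose methyl ether 21 leaves C7 as the only ketone. Reduction from the α face gives the 7β-alcohol 22, protected as 23. A diol route would need a selective oxidation of one of two secondary alcohols. Here the two carbons are differentiated by oxidation state, and the methyl enol ether is inert to fluoride, so the silyl enol ether of ring A can be cleaved beside it.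

**Key disconnection (18 ⇒ 17).** C5–C6 and C1–C2 are cut together. Acyclic 17 has one stereocentre (C10), against three in 18, and no ring. The forward cycloaddition must give the trans fusion and must choose the diene face that puts the C6 methyl syn to the C10 methyl. To sharpen the modest substrate bias the enol ether is (Z) and bulky, the C11–C12 arm carries a triisopropylsilyl ether so that it is clearly larger than methyl, and the reaction is run at the lowest workable temperature.

**Acyclic chain (17 ⇒ 16 ⇒ 13 ⇒ 12 ⇒ 11 ⇒ 9 + 10, with 2).** The allenyl ketone comes from carbinol 16 by oxidation as the last step, because a free C7 ketone would enolise at C8 in competition with dienol ether formation. The dienol ether comes from vinyl ketone 13, the vinyl ketone from Weinreb amide 12 and vinylmagnesium bromide 2, and the allenyl carbinol 11 from aldehyde acid 9 and 1-bromobut-2-yne 10 with indium in water.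

**Ring cleavage and quaternary centre (9 ⇒ 7 ⇒ 6 ⇒ 5 ⇒ 3 ⇒ 1 + 2).** The aldehyde and acid ends of 9 are the two carbons of the Δ1(6) silyl enol ether 7, cleaved by ozone. Ketone 6 comes from the vinyl ketone 3 by hydroboration (5) and silylation. 3 comes from 3-methylcyclohex-2-en-1-one 1 by catalytic asymmetric conjugate vinylation, which sets C10 at the outset in an unhindered setting.

## Roads not taken

**Alternative 1:** The lactone C14–O bond is cut. The 3-substituted cyclobutanone A2 would undergo a catalyst-controlled Baeyer–Villiger oxidation (chiral acid with H2O2, or a monooxygenase) in which one of the two CH2 groups migrates, giving lactone A1 and fixing C13. The merits are real: the lactone arrives in one step at the right oxidation level, and the O12/O14 regiochemistry problem does not arise. The weak points are that C13 is set by a catalyst next to the C12 ester centre in a matched or mismatched pairing, that selectivities for 3-alkylcyclobutanones are moderate, and that a peroxide is used in the presence of two 1,1-disubstituted alkenes. A1 also still carries C7 and C8 as a bis-silylated diol, so the selective C8 oxidation is postponed, and this cut says nothing about the decalin. For the lactone itself this road is shorter than the five steps from 29 to 37. The chosen plan sets against it that C12 and C13 are fixed together by one anti-selective coupling and that no peroxide stronger than buffered H2O2 meets the methylenes.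

**Alternative 2:** The C8–C9 bond and the oxygen on the future C9 methylene carbon are cut. Nitrile oxide A4 would add across the C10 vinyl group to close ring B as the fused isoxazoline A3. N–O cleavage and dehydration would then give the 9-methylene-8-ketone. This is better than the chosen plan for ring B: the C8 carbonyl and the C9 carbon arrive in place in one step, against the five steps from 18 to 23 and the late Mannich reaction here. Its weakness is the precursor. A4 needs C4, C5, C6, C7 and C10 in place, including the C5–C10 bond between a tertiary and a quaternary carbon beside quaternary C6, made without help from a ring-forming step. The C1 ketone must later be methylenated next to C6. The chosen plan sets against it that the congested C5–C6–C10 array and both rings come from an acyclic precursor with one stereocentre.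

**Alternative 3:** The C9–C10 bond is cut. Alkenyl bromide A6 would cyclise onto the trisubstituted enoate under zerovalent palladium catalysis with formate (reductive Heck reaction) to give A5, creating quaternary C10 with the C9 methylene in place and an ester arm for the side chain. It delivers the C9 methylene for free and is convergent. Its weak points are that the configuration of C10 depends on the conformation of the enoate on ring A, and the required product has the new methyl syn-diaxial to the C6 methyl, so the needed diastereomer forms against strain. Four ring A stereocentres must be set beforehand. C8 must then be oxidised at an allylic position in the presence of other alkenes, and C1 methylenated at a hindered ketone. The chosen plan creates C10 first, by catalysis on a simple enone, and lets it direct C5 and C6.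

Key step: step 11

Assumption: the ligand enantiomers named in steps 1 and 21 are those which the accepted facial models assign to the configurations drawn; if a model proves inverted for these substrates the antipodal ligand is used without other change. TBS = tert-butyldimethylsilyl, TIPS = triisopropylsilyl, TMS = trimethylsilyl; decalin locants and α/β are those defined under "The problem".

## Route

Step 1
Reactants: 1 3-methylcyclohex-2-en-1-one; 2 vinylmagnesium bromide
Product: 3 (S)-3-methyl-3-vinylcyclohexan-1-one
Conditions: 2, Me2AlCl, Et2O, −30 °C; then Cu(OTf)2 (5 mol%), (S,S,S)-phosphoramidite from BINOL and bis(1-phenylethyl)amine (10 mol%), 1, −30 °C; aq. HCl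
Reagents that add atoms: none
Why: Copper-catalysed asymmetric conjugate addition of an alkenylalane to a β-substituted cyclohexenone; the chiral copper–phosphoramidite complex selects the enone face and sets the quaternary centre (C10 of the target), and the alkenyl group transfers in preference to methyl.

Step 2
Reactants: 3 (S)-3-methyl-3-vinylcyclohexan-1-one
Product: 5 (R)-3-(2-hydroxyethyl)-3-methylcyclohexan-1-one, via catechol boronate 4 (not isolated)
Conditions: catecholborane, RhCl(PPh3)3 (2 mol%), THF, 0 °C to rt; then H2O2, pH 7 phosphate buffer, 0 °C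
Reagents that add atoms: catecholborane, B1Oc2ccccc2O1 (in 4); hydrogen peroxide, OO
Why: Rhodium-catalysed hydroboration is anti-Markovnikov for terminal alkenes and much faster than uncatalysed reduction of the ketone by catecholborane; buffered peroxide oxidation gives the primary alcohol without Baeyer–Villiger oxidation.

Step 3
Reactants: 5 (R)-3-(2-hydroxyethyl)-3-methylcyclohexan-1-one
Product: 6 (R)-3-methyl-3-[2-(triisopropylsilyloxy)ethyl]cyclohexan-1-one
Conditions: TIPSCl, imidazole, DMF, rt
Reagents that add atoms: triisopropylsilyl chloride, CC(C)[Si](Cl)(C(C)C)C(C)C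
Why: Silylation of a primary alcohol; the TIPS ether survives every step up to step 20 and makes the C11–C12 arm clearly larger than methyl for the key step.

Step 4
Reactants: 6 (R)-3-methyl-3-[2-(triisopropylsilyloxy)ethyl]cyclohexan-1-one
Product: 7 (R)-triisopropyl{2-[1-methyl-3-(trimethylsilyloxy)cyclohex-3-en-1-yl]ethoxy}silane
Conditions: LiN(iPr)2, THF, −78 °C; TMSCl, Et3N, −78 °C to 0 °C
Reagents that add atoms: chlorotrimethylsilane, C[Si](C)(C)Cl
Why: Kinetic enolisation with a hindered amide base removes a proton from C6 of the ketone and not from the neopentyl C2, so trapping gives the Δ1(6) silyl enol ether needed for cleavage on the side remote from the quaternary carbon.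

Step 5
Reactants: 7 (R)-triisopropyl{2-[1-methyl-3-(trimethylsilyloxy)cyclohex-3-en-1-yl]ethoxy}silane
Product: 9 (R)-3-methyl-6-oxo-3-[2-(triisopropylsilyloxy)ethyl]hexanoic acid, via trimethylsilyl ester 8 (not isolated)
Conditions: O3, CH2Cl2, −78 °C; PPh3, −78 °C to rt; aqueous work-up
Reagents that add atoms: ozone, [O-][O+]=O
Why: Ozonolysis of a silyl enol ether: the oxygen-bearing alkene carbon leaves as the carboxyl (through its silyl ester) and the other as the aldehyde, which differentiates the two chain ends in one step and leaves the quaternary stereocentre untouched.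

Step 6
Reactants: 9 (R)-3-methyl-6-oxo-3-[2-(triisopropylsilyloxy)ethyl]hexanoic acid; 10 1-bromobut-2-yne
Product: 11 (3R)-6-hydroxy-3,7-dimethyl-3-[2-(triisopropylsilyloxy)ethyl]nona-7,8-dienoic acid (both C6 epimers)
Conditions: In powder, THF/H2O (1:1), rt
Reagents that add atoms: none
Why: Indium-mediated Barbier reaction in water; γ-substituted propargyl bromides react in the SE2′ sense to give α-allenyl carbinols and the free acid is tolerated; the new carbinol centre is oxidised in step 10, so its configuration is immaterial.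

Step 7
Reactants: 11 (3R)-6-hydroxy-3,7-dimethyl-3-[2-(triisopropylsilyloxy)ethyl]nona-7,8-dienoic acid
Product: 12 (3R)-6-hydroxy-N-methoxy-N,3,7-trimethyl-3-[2-(triisopropylsilyloxy)ethyl]nona-7,8-dienamide
Conditions: MeNH(OMe)·HCl, EDCI, HOBt (cat.), N-methylmorpholine, CH2Cl2, 0 °C to rt
Reagents that add atoms: N,O-dimethylhydroxylamine hydrochloride, CNOC.Cl
Why: Carbodiimide amide coupling to the Weinreb amide; the secondary alcohol does not compete with the amine nucleophile.

Step 8
Reactants: 12 (3R)-6-hydroxy-N-methoxy-N,3,7-trimethyl-3-[2-(triisopropylsilyloxy)ethyl]nona-7,8-dienamide; 2 vinylmagnesium bromide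
Product: 13 (5R)-8-hydroxy-5,9-dimethyl-5-[2-(triisopropylsilyloxy)ethyl]undeca-1,9,10-trien-3-one
Conditions: 2 (3.5 equiv), THF, −20 °C to 0 °C; inverse quench into cold aq. NaHSO4
Reagents that add atoms: none
Why: Weinreb ketone synthesis: the chelated tetrahedral adduct prevents double addition and the first equivalent of Grignard reagent is consumed by the hydroxyl; the cold acidic inverse quench avoids conjugate addition of the liberated amine to the vinyl ketone.

Step 9
Reactants: 13 (5R)-8-hydroxy-5,9-dimethyl-5-[2-(triisopropylsilyloxy)ethyl]undeca-1,9,10-trien-3-one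
Product: 16 (7R,8Z)-9-(TBSO)-3,7-dimethyl-7-[2-(TIPSO)ethyl]undeca-1,2,8,10-tetraen-4-ol, via trimethylsilyl ether 14 (not isolated), via bis-silylated dienol ether 15 (not isolated)
Conditions: TMSCl, Et3N, CH2Cl2, 0 °C; TBSOTf, −78 °C to 0 °C; then K2CO3, MeOH, 0 °C
Reagents that add atoms: chlorotrimethylsilane, C[Si](C)(C)Cl (in 14 and 15); tert-butyldimethylsilyl triflate, CC(C)(C)[Si](C)(C)OS(=O)(=O)C(F)(F)F
Why: Soft enolisation (silyl triflate and amine) of the vinyl ketone can only occur towards C5 and gives the (Z)-2-silyloxydiene with the bulky C10 cis to oxygen; the carbinol is masked for this operation as a TMS ether, which brief methanolysis removes while the TBS dienol ether stays.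

Step 10
Reactants: 16 (7R,8Z)-9-(TBSO)-3,7-dimethyl-7-[2-(TIPSO)ethyl]undeca-1,2,8,10-tetraen-4-ol
Product: 17 (7R,8Z)-9-(TBSO)-3,7-dimethyl-7-[2-(TIPSO)ethyl]undeca-1,2,8,10-tetraen-4-one
Conditions: Dess–Martin periodinane, NaHCO3, CH2Cl2, 0 °C; rapid filtration through Et3N-deactivated silica
Reagents that add atoms: none
Why: Dess–Martin oxidation of the allenyl carbinol under buffered, non-acidic conditions that silyl enol ethers tolerate; the stereorandom carbinol centre disappears and the dienophile is unveiled last.

Step 11
Reactants: 17 (7R,8Z)-9-(TBSO)-3,7-dimethyl-7-[2-(TIPSO)ethyl]undeca-1,2,8,10-tetraen-4-one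
Product: 18 4-(TBSO)-6β,10β-dimethyl-1-methylene-10α-[2-(TIPSO)ethyl]-5αH-decal-3-en-7-one
Conditions: toluene (0.01 M), BHT, 80 °C, base-washed glassware
Reagents that add atoms: none
Why: Thermal intramolecular Diels–Alder reaction of a 1,7,9-decatrien-3-one whose dienophile is the ketone-conjugated C6=C1 bond of an α-methyl allenyl ketone; the closest known type is the cycloaddition of decatrienones and of allenyl ketone dienophiles. The concerted, asynchronous [4+2] addition joins C1 to C2 (the bond to the enone β-carbon leads) and C5 to C6, and the orthogonal distal π bond of the allene remains as the C1 methylene. Ring A closes as the cyclohexene of the cycloaddition itself, and ring B closes through the four-atom tether C7–C10, which spans the new C5–C6 bond in a chair-like six-membered array. C6 is set relative to C5 by the exo placement of the tether carbonyl with the C6 methyl endo, the usual preference of α-methyl enone dienophiles, in a chair in which C4 and C1 are both equatorial on the forming ring B; this gives the trans fusion (5α-H, 6β-CH3). The diene face is chosen by C10: in that chair the position that eclipses the (Z)-silyloxy group and faces the incoming C6 methyl is taken by the C10 methyl, and the larger CH2CH2OTIPS arm lies outside, so the C6 and C10 methyl groups end up syn. The tether forces the silyloxy carbon and the acyl-bearing carbon into a 1,3 relationship, so the silyloxy group raises the diene HOMO without directing, and the sp carbon C1 keeps the forming quaternary centre uncrowded. The step needs trans over cis fusion and the correct diene face; the (Z)-enol ether, the bulky arm and the lowest workable temperature secure what the substrate can give, and the unwanted isomers are diastereomers that should be separable.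

Step 12
Reactants: 18 4-(TBSO)-6β,10β-dimethyl-1-methylene-10α-[2-(TIPSO)ethyl]-5αH-decal-3-en-7-one
Product: 19 8α-hydroxy-4-(TBSO)-6β,10β-dimethyl-1-methylene-10α-[2-(TIPSO)ethyl]-5αH-decal-3-en-7-one
Conditions: KN(SiMe3)2, THF, −78 °C; 2-(phenylsulfonyl)-3-phenyloxaziridine, −78 °C; AcOH quench
Reagents that add atoms: 2-(phenylsulfonyl)-3-phenyloxaziridine, O=S(=O)(c1ccccc1)N1OC1c1ccccc1
Why: Enolate hydroxylation with an N-sulfonyloxaziridine: the ketone can enolise only towards C8 (C6 is quaternary) and the oxidant should arrive on the α face, away from the two axial methyl groups; the C8 configuration is lost again in step 13.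

Step 13
Reactants: 19 8α-hydroxy-4-(TBSO)-6β,10β-dimethyl-1-methylene-10α-[2-(TIPSO)ethyl]-5αH-decal-3-en-7-one
Product: 20 8-hydroxy-4-(TBSO)-6β,10β-dimethyl-1-methylene-10α-[2-(TIPSO)ethyl]-5αH-decala-3,8-dien-7-one (diosphenol)
Conditions: Dess–Martin periodinane, NaHCO3, CH2Cl2, rt
Reagents that add atoms: none
Why: Dess–Martin oxidation of the α-hydroxy ketone gives the 7,8-dione, which can enolise only towards C9 and is expected to rest as the diosphenol.

Step 14
Reactants: 20 8-hydroxy-4-(TBSO)-6β,10β-dimethyl-1-methylene-10α-[2-(TIPSO)ethyl]-5αH-decala-3,8-dien-7-one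
Product: 21 8-methoxy-4-(TBSO)-6β,10β-dimethyl-1-methylene-10α-[2-(TIPSO)ethyl]-5αH-decala-3,8-dien-7-one
Conditions: MeI, K2CO3, acetone, rt
Reagents that add atoms: iodomethane, CI
Why: O-Alkylation of the diosphenolate; the methyl enol ether stores the future C8 ketone in a form inert to fluoride, base, hydride and one-electron reductants and leaves C7 as the only carbonyl of ring B.

Step 15
Reactants: 21 8-methoxy-4-(TBSO)-6β,10β-dimethyl-1-methylene-10α-[2-(TIPSO)ethyl]-5αH-decala-3,8-dien-7-one
Product: 22 8-methoxy-4-(TBSO)-6β,10β-dimethyl-1-methylene-10α-[2-(TIPSO)ethyl]-5αH-decala-3,8-dien-7β-ol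
Conditions: iBu2AlH, CH2Cl2, −78 °C; potassium sodium tartrate work-up
Reagents that add atoms: none
Why: 1,2-Reduction of the enone carbonyl by iBu2AlH: hydride comes from the α face, anti to the axial C6 and C10 methyl groups, and sets the 7β (equatorial) alcohol of the target.

Step 16
Reactants: 22 8-methoxy-4-(TBSO)-6β,10β-dimethyl-1-methylene-10α-[2-(TIPSO)ethyl]-5αH-decala-3,8-dien-7β-ol
Product: 23 4,7β-bis(TBSO)-8-methoxy-6β,10β-dimethyl-1-methylene-10α-[2-(TIPSO)ethyl]-5αH-decala-3,8-diene
Conditions: TBSOTf, 2,6-lutidine, CH2Cl2, −40 °C to 0 °C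
Reagents that add atoms: tert-butyldimethylsilyl triflate, CC(C)(C)[Si](C)(C)OS(=O)(=O)C(F)(F)F
Why: Silyl triflate silylation of a hindered secondary alcohol under basic conditions that leave both enol ethers intact; the group blocks O7 during the two acylations.

Step 17
Reactants: 23 4,7β-bis(TBSO)-8-methoxy-6β,10β-dimethyl-1-methylene-10α-[2-(TIPSO)ethyl]-5αH-decala-3,8-diene
Product: 24 7β-(TBSO)-8-methoxy-6β,10β-dimethyl-1-methylene-10α-[2-(TIPSO)ethyl]-5αH-decal-8-en-4-one
Conditions: Bu4NF, AcOH (1:1), THF, −20 °C to 0 °C
Reagents that add atoms: none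
Why: Buffered fluoride cleaves the silyl enol ether at silicon and the enolate is protonated at C3, so the C5 centre set in step 11 is not touched; the methyl enol ether, the hindered C7 silyl ether and the TIPS ether are stable to these conditions.

Step 18
Reactants: 24 7β-(TBSO)-8-methoxy-6β,10β-dimethyl-1-methylene-10α-[2-(TIPSO)ethyl]-5αH-decal-8-en-4-one
Product: 25 7β-(TBSO)-8-methoxy-6β,10β-dimethyl-1-methylene-10α-[2-(TIPSO)ethyl]-5αH-decal-8-en-4α-ol
Conditions: SmI2, H2O, Et3N, THF, 0 °C
Reagents that add atoms: none
Why: Ketyl (single-electron) reduction with SmI2 gives the thermodynamically preferred alcohol: the oxygen takes the equatorial α position away from the two syn-axial methyl groups and the small proton is delivered to the β face that hydride reagents cannot reach, as in dissolving-metal reduction of ketones flanked by axial methyl groups. No other reducible group is present and the ketone is consumed before C5 can epimerise.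

Step 19
Reactants: 25 7β-(TBSO)-8-methoxy-6β,10β-dimethyl-1-methylene-10α-[2-(TIPSO)ethyl]-5αH-decal-8-en-4α-ol
Product: 26 4α-isobutyryloxy-7β-(TBSO)-8-methoxy-6β,10β-dimethyl-1-methylene-10α-[2-(TIPSO)ethyl]-5αH-decal-8-ene
Conditions: isobutyryl chloride, pyridine, DMAP (cat.), CH2Cl2, 0 °C to rt
Reagents that add atoms: isobutyryl chloride, CC(C)C(Cl)=O
Why: DMAP-catalysed acylation of the only free hydroxyl.

Step 20
Reactants: 26 4α-isobutyryloxy-7β-(TBSO)-8-methoxy-6β,10β-dimethyl-1-methylene-10α-[2-(TIPSO)ethyl]-5αH-decal-8-ene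
Product: 27 4α-isobutyryloxy-7β-(TBSO)-10α-(2-hydroxyethyl)-8-methoxy-6β,10β-dimethyl-1-methylene-5αH-decal-8-ene
Conditions: Bu4NF, AcOH, THF, rt
Reagents that add atoms: none
Why: Fluoride cleavage of the primary TIPS ether; the neopentyl secondary C7 silyl ether reacts far more slowly and the acetic acid buffer protects the ester.

Step 21
Reactants: 27 4α-isobutyryloxy-7β-(TBSO)-10α-(2-hydroxyethyl)-8-methoxy-6β,10β-dimethyl-1-methylene-5αH-decal-8-ene; 28 4-vinyl-1,3-dioxolan-2-one
Product: 29 (12R,13R)-diol: 27 with the C10 arm extended to CH2–CH(OH)–CH(CH2OH)–CH=CH2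
Conditions: [Ir(cod)Cl]2 (2.5 mol%), (S)-SEGPHOS (5 mol%), 4-cyano-3-nitrobenzoic acid (10 mol%), K3PO4 (cat.), THF, 60 °C
Reagents that add atoms: none
Why: Iridium-catalysed transfer-hydrogenative carbonyl (hydroxymethyl)allylation (Krische-type coupling) from the alcohol oxidation level: the alcohol is dehydrogenated to the aldehyde, which is captured by the (hydroxymethyl)allyl–iridium species formed from 28 by ionisation and loss of CO2. The closed chair transition state gives the anti adduct and the chiral bisphosphine sets C12 and C13 together as R,R, overriding the remote C10 centre.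

Step 22
Reactants: 29 (12R,13R)-diol
Product: 30 (12R,13R)-14-(TBSO)-12-ol: 29 with the primary hydroxyl silylated
Conditions: TBSCl, imidazole, CH2Cl2, 0 °C
Reagents that add atoms: tert-butyldimethylsilyl chloride, CC(C)(C)[Si](C)(C)Cl
Why: Selective silylation of the primary hydroxyl; O12 stays free for the ester.

Step 23
Reactants: 30 (12R,13R)-14-(TBSO)-12-ol
Product: 31 (12R,13R)-12-tigloyloxy-14-(TBSO) vinyl compound
Conditions: (E)-2-methylbut-2-enoyl chloride, pyridine, DMAP, CH2Cl2, 0 °C to rt
Reagents that add atoms: (E)-2-methylbut-2-enoyl chloride, C/C=C(\C)C(Cl)=O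
Why: Acylation of the secondary C12 alcohol; with the tiglate in place only O14 can later lactonise onto C16.

Step 24
Reactants: 31 (12R,13R)-12-tigloyloxy-14-(TBSO) vinyl compound
Product: 33 (12R,13R)-12-tigloyloxy-14-(TBSO)-16-ol, via catechol boronate 32 (not isolated)
Conditions: catecholborane, RhCl(PPh3)3 (3 mol%), THF, rt; then H2O2, pH 7 phosphate buffer, 0 °C
Reagents that add atoms: catecholborane, B1Oc2ccccc2O1 (in 32); hydrogen peroxide, OO
Why: Rhodium-catalysed hydroboration reacts with the monosubstituted terminal alkene far faster than with the 1,1-disubstituted C1 methylene, the trisubstituted enol ether or the enoate, and places boron on the terminal carbon C16; buffered oxidation spares the esters.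

Step 25
Reactants: 33 (12R,13R)-12-tigloyloxy-14-(TBSO)-16-ol
Product: 34 (12R,13R)-12-tigloyloxy-14-(TBSO)-16-oic acid
Conditions: (Pr4N)RuO4 (10 mol%), N-methylmorpholine N-oxide monohydrate, MeCN, rt
Reagents that add atoms: N-methylmorpholine N-oxide, C[N+]1([O-])CCOCC1; water, O
Why: Ley–Griffith oxidation in the presence of water takes the primary alcohol through the aldehyde hydrate to the carboxylic acid under neutral conditions that the enol ether and the alkenes tolerate.

Step 26
Reactants: 34 (12R,13R)-12-tigloyloxy-14-(TBSO)-16-oic acid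
Product: 37 9-demethylene ketol lactone: 39 with CH2 at C9, via hydroxy acid 35 (not isolated), via silylated lactone 36 (not isolated)
Conditions: 48% aq. HF, MeCN, 0 °C to rt
Reagents that add atoms: water, O
Why: Aqueous HF hydrolyses the methyl enol ether to the C8 ketone and removes the primary silyl ether, whereupon the γ-hydroxy acid closes to the lactone (5-exo acyl substitution, O12 being blocked); the hindered C7 silyl ether is cleaved last. The esters and the C1 methylene are stable to these conditions.

Step 27
Reactants: 37 9-demethylene ketol lactone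
Product: 39 CNP0148909.1, via Mannich base 38 (not isolated)
Conditions: paraformaldehyde, N-methylanilinium trifluoroacetate, THF, reflux
Reagents that add atoms: formaldehyde (from paraformaldehyde), C=O; N-methylaniline, CNc1ccccc1 (in 38)
Why: Acid-catalysed Mannich reaction with formaldehyde followed by loss of the amine (direct α-methylenation of a ketone): only C9 carries the two hydrogens needed for elimination, so an adduct at C7 can only revert, and the lactone and esters do not enolise under these conditions.

## Compound list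

1 | 3-methylcyclohex-2-en-1-one | CC1=CC(=O)CCC1 | starting material
2 | vinylmagnesium bromide | C=C[Mg]Br | starting material
3 | (S)-3-methyl-3-vinylcyclohexan-1-one | C=C[C@@]1(C)CCCC(=O)C1 | intermediate
4 | (S)-3-[2-(1,3,2-benzodioxaborol-2-yl)ethyl]-3-methylcyclohexan-1-one | B1(CC[C@@]2(C)CCCC(=O)C2)Oc2ccccc2O1 | intermediate
5 | (R)-3-(2-hydroxyethyl)-3-methylcyclohexan-1-one | OCC[C@@]1(C)CCCC(=O)C1 | intermediate
6 | (R)-3-methyl-3-[2-(triisopropylsilyloxy)ethyl]cyclohexan-1-one | CC(C)[Si](OCC[C@@]1(C)CCCC(=O)C1)(C(C)C)C(C)C | intermediate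
7 | (R)-triisopropyl{2-[1-methyl-3-(trimethylsilyloxy)cyclohex-3-en-1-yl]ethoxy}silane | C[Si](C)(C)OC1=CCC[C@](C)(CCO[Si](C(C)C)(C(C)C)C(C)C)C1 | intermediate
8 | trimethylsilyl (R)-3-methyl-6-oxo-3-[2-(triisopropylsilyloxy)ethyl]hexanoate | O=CCC[C@](C)(CCO[Si](C(C)C)(C(C)C)C(C)C)CC(=O)O[Si](C)(C)C | intermediate
9 | (R)-3-methyl-6-oxo-3-[2-(triisopropylsilyloxy)ethyl]hexanoic acid | O=CCC[C@](C)(CCO[Si](C(C)C)(C(C)C)C(C)C)CC(O)=O | intermediate
10 | 1-bromobut-2-yne | CC#CCBr | starting material
11 | (3R)-6-hydroxy-3,7-dimethyl-3-[2-(triisopropylsilyloxy)ethyl]nona-7,8-dienoic acid (C6 epimers) | C=C=C(C)C(O)CC[C@](C)(CCO[Si](C(C)C)(C(C)C)C(C)C)CC(O)=O | intermediate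
12 | (3R)-6-hydroxy-N-methoxy-N,3,7-trimethyl-3-[2-(triisopropylsilyloxy)ethyl]nona-7,8-dienamide | C=C=C(C)C(O)CC[C@](C)(CCO[Si](C(C)C)(C(C)C)C(C)C)CC(=O)N(C)OC | intermediate
13 | (5R)-8-hydroxy-5,9-dimethyl-5-[2-(triisopropylsilyloxy)ethyl]undeca-1,9,10-trien-3-one | C=C=C(C)C(O)CC[C@](C)(CCO[Si](C(C)C)(C(C)C)C(C)C)CC(=O)C=C | intermediate
14 | trimethylsilyl ether of 13 at the carbinol | C=C=C(C)C(O[Si](C)(C)C)CC[C@](C)(CCO[Si](C(C)C)(C(C)C)C(C)C)CC(=O)C=C | intermediate
15 | (Z)-TBS dienol ether of 14 | C=C=C(C)C(O[Si](C)(C)C)CC[C@](C)(CCO[Si](C(C)C)(C(C)C)C(C)C)/C=C(O[Si](C)(C)C(C)(C)C)/C=C | intermediate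
16 | (7R,8Z)-9-(TBSO)-3,7-dimethyl-7-[2-(TIPSO)ethyl]undeca-1,2,8,10-tetraen-4-ol | C=C=C(C)C(O)CC[C@](C)(CCO[Si](C(C)C)(C(C)C)C(C)C)/C=C(O[Si](C)(C)C(C)(C)C)/C=C | intermediate
17 | (7R,8Z)-9-(TBSO)-3,7-dimethyl-7-[2-(TIPSO)ethyl]undeca-1,2,8,10-tetraen-4-one | C=C=C(C)C(=O)CC[C@](C)(CCO[Si](C(C)C)(C(C)C)C(C)C)/C=C(O[Si](C)(C)C(C)(C)C)/C=C | intermediate
18 | 4-(TBSO)-6β,10β-dimethyl-1-methylene-10α-[2-(TIPSO)ethyl]-5αH-decal-3-en-7-one | C=C1CC=C(O[Si](C)(C)C(C)(C)C)[C@H]2[C@@]1(C)C(=O)CC[C@]2(C)CCO[Si](C(C)C)(C(C)C)C(C)C | intermediate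
19 | 8α-hydroxy derivative of 18 | C=C1CC=C(O[Si](C)(C)C(C)(C)C)[C@H]2[C@@]1(C)C(=O)[C@H](O)C[C@]2(C)CCO[Si](C(C)C)(C(C)C)C(C)C | intermediate
20 | diosphenol: 8-hydroxy-decala-3,8-dien-7-one | C=C1CC=C(O[Si](C)(C)C(C)(C)C)[C@H]2[C@@]1(C)C(=O)C(O)=C[C@]2(C)CCO[Si](C(C)C)(C(C)C)C(C)C | intermediate
21 | 8-methoxy-decala-3,8-dien-7-one | C=C1CC=C(O[Si](C)(C)C(C)(C)C)[C@H]2[C@@]1(C)C(=O)C(OC)=C[C@]2(C)CCO[Si](C(C)C)(C(C)C)C(C)C | intermediate
22 | 8-methoxy-decala-3,8-dien-7β-ol | C=C1CC=C(O[Si](C)(C)C(C)(C)C)[C@H]2[C@@]1(C)[C@@H](O)C(OC)=C[C@]2(C)CCO[Si](C(C)C)(C(C)C)C(C)C | intermediate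
23 | 4,7β-bis(TBSO)-8-methoxy-decala-3,8-diene | C=C1CC=C(O[Si](C)(C)C(C)(C)C)[C@H]2[C@@]1(C)[C@@H](O[Si](C)(C)C(C)(C)C)C(OC)=C[C@]2(C)CCO[Si](C(C)C)(C(C)C)C(C)C | intermediate
24 | 7β-(TBSO)-8-methoxy-decal-8-en-4-one | C=C1CCC(=O)[C@H]2[C@@]1(C)[C@@H](O[Si](C)(C)C(C)(C)C)C(OC)=C[C@]2(C)CCO[Si](C(C)C)(C(C)C)C(C)C | intermediate
25 | 7β-(TBSO)-8-methoxy-decal-8-en-4α-ol | C=C1CC[C@@H](O)[C@H]2[C@@]1(C)[C@@H](O[Si](C)(C)C(C)(C)C)C(OC)=C[C@]2(C)CCO[Si](C(C)C)(C(C)C)C(C)C | intermediate
26 | 4α-isobutyrate of 25 | C=C1CC[C@@H](OC(=O)C(C)C)[C@H]2[C@@]1(C)[C@@H](O[Si](C)(C)C(C)(C)C)C(OC)=C[C@]2(C)CCO[Si](C(C)C)(C(C)C)C(C)C | intermediate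
27 | C12 primary alcohol | C=C1CC[C@@H](OC(=O)C(C)C)[C@H]2[C@@]1(C)[C@@H](O[Si](C)(C)C(C)(C)C)C(OC)=C[C@]2(C)CCO | intermediate
28 | 4-vinyl-1,3-dioxolan-2-one | C=CC1COC(=O)O1 | starting material
29 | (12R,13R)-12,14-diol with C13 vinyl | C=C1CC[C@@H](OC(=O)C(C)C)[C@H]2[C@@]1(C)[C@@H](O[Si](C)(C)C(C)(C)C)C(OC)=C[C@]2(C)C[C@@H](O)[C@@H](CO)C=C | intermediate
30 | (12R,13R)-14-(TBSO)-12-ol | C=C1CC[C@@H](OC(=O)C(C)C)[C@H]2[C@@]1(C)[C@@H](O[Si](C)(C)C(C)(C)C)C(OC)=C[C@]2(C)C[C@@H](O)[C@@H](CO[Si](C)(C)C(C)(C)C)C=C | intermediate
31 | (12R,13R)-12-tiglate | C=C1CC[C@@H](OC(=O)C(C)C)[C@H]2[C@@]1(C)[C@@H](O[Si](C)(C)C(C)(C)C)C(OC)=C[C@]2(C)C[C@@H](OC(=O)/C(C)=C/C)[C@@H](CO[Si](C)(C)C(C)(C)C)C=C | intermediate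
32 | C16 catechol boronate | C=C1CC[C@@H](OC(=O)C(C)C)[C@H]2[C@@]1(C)[C@@H](O[Si](C)(C)C(C)(C)C)C(OC)=C[C@]2(C)C[C@@H](OC(=O)/C(C)=C/C)[C@@H](CO[Si](C)(C)C(C)(C)C)CCB1Oc2ccccc2O1 | intermediate
33 | C16 primary alcohol | C=C1CC[C@@H](OC(=O)C(C)C)[C@H]2[C@@]1(C)[C@@H](O[Si](C)(C)C(C)(C)C)C(OC)=C[C@]2(C)C[C@@H](OC(=O)/C(C)=C/C)[C@@H](CO[Si](C)(C)C(C)(C)C)CCO | intermediate
34 | C16 carboxylic acid | C=C1CC[C@@H](OC(=O)C(C)C)[C@H]2[C@@]1(C)[C@@H](O[Si](C)(C)C(C)(C)C)C(OC)=C[C@]2(C)C[C@@H](OC(=O)/C(C)=C/C)[C@@H](CO[Si](C)(C)C(C)(C)C)CC(O)=O | intermediate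
35 | 14-hydroxy-16-oic acid with C8 ketone and C7 OTBS | C=C1CC[C@@H](OC(=O)C(C)C)[C@H]2[C@@]1(C)[C@@H](O[Si](C)(C)C(C)(C)C)C(=O)C[C@]2(C)C[C@@H](OC(=O)/C(C)=C/C)[C@@H](CO)CC(O)=O | intermediate
36 | lactone with C7 OTBS | C=C1CC[C@@H](OC(=O)C(C)C)[C@H]2[C@@]1(C)[C@@H](O[Si](C)(C)C(C)(C)C)C(=O)C[C@]2(C)C[C@@H](OC(=O)/C(C)=C/C)[C@H]1COC(=O)C1 | intermediate
37 | 9-demethylene ketol lactone | C=C1CC[C@@H](OC(=O)C(C)C)[C@H]2[C@@]1(C)[C@@H](O)C(=O)C[C@]2(C)C[C@@H](OC(=O)/C(C)=C/C)[C@H]1COC(=O)C1 | intermediate
38 | C9 (N-methylanilino)methyl Mannich base | C=C1CC[C@@H](OC(=O)C(C)C)[C@H]2[C@@]1(C)[C@@H](O)C(=O)C(CN(C)c3ccccc3)[C@]2(C)C[C@@H](OC(=O)/C(C)=C/C)[C@H]1COC(=O)C1 | intermediate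
39 | CNP0148909.1, (4R,5R,6R,7R,10R,12R,13R) in route numbering | C=C1CC[C@@H](OC(=O)C(C)C)[C@H]2[C@@]1(C)[C@@H](O)C(=O)C(=C)[C@]2(C)C[C@@H](OC(=O)/C(C)=C/C)[C@H]1COC(=O)C1 | target

## Step count and least certain steps

Total step count: 27. Longest linear sequence: 27 steps from 1 (all reagents other than 1, 2, 10 and 28 are used as purchased).

**Step 11 (key step).** Most likely to go wrong is discrimination between the two diene faces. The C10 methyl and the CH2CH2OTIPS arm differ only modestly in size at the congested position of the chair. The trans fusion also rests on the exo-carbonyl preference of an α-methyl enone, so formation of cis-fused and C10-mismatched adducts is the main risk. Fallback: move from substrate control to reagent control. 17 is cyclised at −78 °C in CH2Cl2 with a chiral oxazaborolidinium Lewis acid (the o-tolyl oxazaborolidine of diphenylprolinol activated with Tf2NH). The catalyst antipode is chosen to shield the dienophile face that leads to the unwanted C5/C6 configuration, so catalyst and C10 bias reinforce each other. It sets out from 17 and returns at 18 and makes no new compound (F0).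

**Step 1.** The unsubstituted vinyl group is the hardest alkenyl group to transfer with high enantioselectivity, and competing methyl transfer or erosion of selectivity by magnesium salts is possible. Fallback: from 1, copper-catalysed (CuCl2·2H2O with a chiral N-heterocyclic carbene ligand) conjugate addition of the [1-(trimethylsilyl)vinyl]alane made from trimethylsilylacetylene and iBu2AlH gives the silylvinyl ketone F1. Protodesilylation (CF3CO2H, CH2Cl2) returns to 3.

**Step 9.** The one-flask sequence depends on clean differentiation of two silyl groups; silyl scrambling, or methanolysis of the dienol ether during removal of the TMS ether, would lower the yield. Fallback: from 13, acetylation (Ac2O, pyridine) gives acetate F2, soft enolisation (TBSOTf, Et3N) gives acetate dienol ether F3, and iBu2AlH at −78 °C removes the acetate to return at 16.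

**Step 18.** If hydrogen delivery to the ketyl is kinetically controlled from the open α face, the axial 4β-alcohol forms; slow reduction would also allow epimerisation at C5. Fallback: from 24, reduction with LiBH(s-Bu)3 gives the axial alcohol F4. This is then equilibrated to the equatorial epimer by reversible hydride transfer (Al(OiPr)3, i-PrOH with a trace of acetone, toluene, heat; Meerwein–Ponndorf–Verley/Oppenauer equilibration), returning at 25.

**Step 21.** The polyfunctional, β-quaternary alcohol may dehydrogenate slowly, the iridium hydride may isomerise the C1 methylene into the ring, and anti selectivity may erode at the temperature needed. Fallback: from 27, Dess–Martin oxidation gives aldehyde F5. Allylboration at −78 °C with the (E)-γ-(silyloxymethyl)allyl diisopinocampheylborane then gives the anti adduct with O14 already silylated. The borane is made from tert-butyl(buta-2,3-dien-1-yloxy)dimethylsilane and (Ipc)2BH after thermal 1,3-boratropic equilibration. This returns at 30.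

**Step 27.** Under the acidic, heated conditions the α-ketol may enolise towards C7 (ketol transposition or epimerisation) and the amine may add reversibly to the product enone. Fallback: the methylene is installed before the ketol is unmasked. From 34, dimethylmethyleneammonium iodide in CH2Cl2 reacts at C9 of the methyl enol ether to give the Mannich base F6. N-Methylation (MeI) and NaHCO3 give the silyl-protected enone acid F7, and 48% aq. HF in MeCN closes the lactone and frees the C7 hydroxyl, returning at 39.

## Further compounds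

F0 | step 11 | none | none
F1 | step 1 | (S)-3-methyl-3-[1-(trimethylsilyl)vinyl]cyclohexan-1-one | C=C([Si](C)(C)C)[C@@]1(C)CCCC(=O)C1
F2 | step 9 | acetate of 13 at the carbinol | C=C=C(C)C(OC(C)=O)CC[C@](C)(CCO[Si](C(C)C)(C(C)C)C(C)C)CC(=O)C=C
F3 | step 9 | (Z)-TBS dienol ether of F2 | C=C=C(C)C(OC(C)=O)CC[C@](C)(CCO[Si](C(C)C)(C(C)C)C(C)C)/C=C(O[Si](C)(C)C(C)(C)C)/C=C
F4 | step 18 | 4β (axial) epimer of 25 | C=C1CC[C@H](O)[C@H]2[C@@]1(C)[C@@H](O[Si](C)(C)C(C)(C)C)C(OC)=C[C@]2(C)CCO[Si](C(C)C)(C(C)C)C(C)C
F5 | step 21 | C12 aldehyde from 27 | C=C1CC[C@@H](OC(=O)C(C)C)[C@H]2[C@@]1(C)[C@@H](O[Si](C)(C)C(C)(C)C)C(OC)=C[C@]2(C)CC=O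
F6 | step 27 | C9 (dimethylamino)methyl ketone from 34 | C=C1CC[C@@H](OC(=O)C(C)C)[C@H]2[C@@]1(C)[C@@H](O[Si](C)(C)C(C)(C)C)C(=O)C(CN(C)C)[C@]2(C)C[C@@H](OC(=O)/C(C)=C/C)[C@@H](CO[Si](C)(C)C(C)(C)C)CC(O)=O
F7 | step 27 | 9-methylene-8-ketone with C7 and C14 OTBS and C16 acid | C=C1CC[C@@H](OC(=O)C(C)C)[C@H]2[C@@]1(C)[C@@H](O[Si](C)(C)C(C)(C)C)C(=O)C(=C)[C@]2(C)C[C@@H](OC(=O)/C(C)=C/C)[C@@H](CO[Si](C)(C)C(C)(C)C)CC(O)=O
A1 | alternative 1 | bis-silyl C7,C8-diol form of the target (Baeyer–Villiger product) | C=C1CC[C@@H](OC(=O)C(C)C)[C@H]2[C@@]1(C)[C@@H](O[Si](C)(C)C(C)(C)C)[C@H](O[Si](C)(C)C(C)(C)C)C(=C)[C@]2(C)C[C@@H](OC(=O)/C(C)=C/C)[C@H]1COC(=O)C1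
A2 | alternative 1 | 3-substituted cyclobutanone precursor of A1 | C=C1CC[C@@H](OC(=O)C(C)C)[C@H]2[C@@]1(C)[C@@H](O[Si](C)(C)C(C)(C)C)[C@H](O[Si](C)(C)C(C)(C)C)C(=C)[C@]2(C)C[C@@H](OC(=O)/C(C)=C/C)C1CC(=O)C1
A3 | alternative 2 | decalin-fused isoxazoline | O=C1CC[C@@H](O[Si](C)(C)C(C)(C)C)[C@H]2[C@@]1(C)[C@@H](O[Si](C)(C)C(C)(C)C)C3=NOC[C@H]3[C@]2(C)CCO[Si](C)(C)C(C)(C)C
A4 | alternative 2 | nitrile oxide precursor of A3 | C=C[C@](C)(CCO[Si](C)(C)C(C)(C)C)[C@H]1[C@H](O[Si](C)(C)C(C)(C)C)CCC(=O)[C@]1(C)[C@@H](O[Si](C)(C)C(C)(C)C)C#[N+][O-]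
A5 | alternative 3 | decalin with C9 methylene and C10 acetate arm | O=C1CC[C@@H](O[Si](C)(C)C(C)(C)C)[C@H]2[C@@]1(C)[C@@H](O[Si](C)(C)C(C)(C)C)CC(=C)[C@]2(C)CC(=O)OC
A6 | alternative 3 | alkenyl bromide enoate precursor of A5 | COC(=O)/C=C(\C)[C@H]1[C@H](O[Si](C)(C)C(C)(C)C)CCC(=O)[C@]1(C)[C@@H](O[Si](C)(C)C(C)(C)C)CC(Br)=C
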